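**Plan**

1. Numbering follows the target's 7-oxabicyclo[4.1.0]hept-3-ene core (C1 quaternary epoxide carbon, C2 and C5 carbinols, C3 heptenyl-bearing, C4 CH2OH-bearing, C6 epoxide CH, O7; side chain C1'–C4') and is used for the same atoms in every intermediate.
2. Retrosynthesis: C5–OH, C2–OH and C4–CH2OH go back to a ketal-masked ketone, a ketone and an ester; the C1–C1' bond is then cut to a glycidic acid (CO2H on C1) and the bis-silyl dienediolate of tiglic acid; then the two oxirane C–O bonds (enone epoxidation), the ketal (oxidative dearomatisation) and the C3–heptenyl bond (Suzuki) are cut, back to dimethyl 2,5-dihydroxyterephthalate.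
3. Forward: the arene is desymmetrised (O-methylation, bromination, alkenylation), dearomatised to the quinone monoketal and epoxidised, and its C1 ester is freed. The side chain is then joined to the complete ring, and two hydride reductions separated by ketal hydrolysis finish the molecule without protecting-group steps. One terephthalate carboxyl becomes C4–CH2OH; the other is the traceless handle lost as CO2.
4. Enabling feature: the oxirane O7–C1–C6 is cis-fused to the six-membered ring and C1 is a ring-fusion carbon. Its oxiranyl σ-radical (from C1–CO2H) can neither invert nor planarise, so it must bond on the face the carboxyl left, and decarboxylation as a radical leaves the oxirane closed.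
5. Stereochemistry: C1 and C6 come from the tartrate-controlled nucleophilic epoxidation and C1 is retained in the coupling; C2 comes from epoxide-directed DIBAL-H reduction (anti), C5 from Luche reduction (syn); the E-alkenes come from the boronic acid and from attack on the s-trans dienediolate.

Key step: step 8

Assumption: L-(+)-diisopropyl tartrate is taken to give the (1R,6S)-epoxide 7 in step 5; if the sense of induction is the opposite, D-(−)-diisopropyl tartrate is used and nothing else changes.

**Route**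

Step 1
Reactants: 1 dimethyl 2,5-dihydroxyterephthalate
Product: 2 dimethyl 2-hydroxy-5-methoxyterephthalate
Conditions: MeI (1.0 equiv), K2CO3 (1.0 equiv), DMF, rt; recovered 1 recycled
Reagents that add atoms: iodomethane (CI)
Why: Williamson O-methylation of one of the two equivalent phenols of the symmetric diol can give only one mono-ether, the diether and unreacted 1 being separable (statistical monoalkylation of a symmetric diol).

Step 2
Reactants: 2 dimethyl 2-hydroxy-5-methoxyterephthalate
Product: 3 dimethyl 3-bromo-2-hydroxy-5-methoxyterephthalate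
Conditions: NBS, i-Pr2NH (10 mol %), CH2Cl2, 0 °C
Reagents that add atoms: N-bromosuccinimide (O=C1CCC(=O)N1Br)
Why: Amine-catalysed electrophilic aromatic bromination is directed ortho to the free phenol, whose para position is blocked by OMe, so bromine should enter C3 and not C6, which is ortho to the weaker methoxy donor.

Step 3
Reactants: 3 dimethyl 3-bromo-2-hydroxy-5-methoxyterephthalate and 4 (E)-hept-1-en-1-ylboronic acid
Product: 5 dimethyl 3-[(E)-hept-1-en-1-yl]-2-hydroxy-5-methoxyterephthalate
Conditions: Pd(OAc)2 (5 mol %), SPhos, K3PO4, toluene/H2O, 80 °C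
Reagents that add atoms: none
Why: Suzuki–Miyaura coupling of the hindered aryl bromide with the alkenylboronic acid under a bulky biarylphosphine proceeds with retention of the E geometry and tolerates the free phenol and both esters.

Step 4
Reactants: 5 dimethyl 3-[(E)-hept-1-en-1-yl]-2-hydroxy-5-methoxyterephthalate
Product: 6 dimethyl 2-[(E)-hept-1-en-1-yl]-6,6-dimethoxy-3-oxocyclohexa-1,4-diene-1,4-dicarboxylate
Conditions: PhI(OAc)2 (1.1 equiv), MeOH, 0 °C
Reagents that add atoms: methanol (CO)
Why: Hypervalent-iodine oxidative dearomatisation of the p-methoxyphenol is completed by methanol attack at the carbon para to the hydroxyl group, giving the quinone monoketal in which the two hydroquinone oxygens are differentiated as the C2 ketone and the C5 dimethyl ketal.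

Step 5
Reactants: 6 dimethyl 2-[(E)-hept-1-en-1-yl]-6,6-dimethoxy-3-oxocyclohexa-1,4-diene-1,4-dicarboxylate
Product: 7 dimethyl (1R,6S)-3-[(E)-hept-1-en-1-yl]-5,5-dimethoxy-2-oxo-7-oxabicyclo[4.1.0]hept-3-ene-1,4-dicarboxylate
Conditions: Ph3COOH, NaHMDS, L-(+)-DIPT, 4 Å MS, toluene, −60 °C; water quench
Reagents that add atoms: trityl hydroperoxide (OOC(c1ccccc1)(c1ccccc1)c1ccccc1)
Why: In this tartrate-mediated Weitz–Scheffer nucleophilic epoxidation the peroxide anion adds to C6, β to both the C2 ketone and the C1 ester of the only trisubstituted enone double bond (the tetrasubstituted C3=C4 bond is inert), and the sodium tartrate aggregate selects the enone face, so C1 and C6 are set together as the cis-fused (1R,6S)-oxirane.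

Step 6
Reactants: 7 dimethyl (1R,6S)-3-[(E)-hept-1-en-1-yl]-5,5-dimethoxy-2-oxo-7-oxabicyclo[4.1.0]hept-3-ene-1,4-dicarboxylate
Product: 9 (1R,6S)-3-[(E)-hept-1-en-1-yl]-5,5-dimethoxy-4-(methoxycarbonyl)-2-oxo-7-oxabicyclo[4.1.0]hept-3-ene-1-carboxylic acid, via trimethylstannyl ester 8 (not isolated)
Conditions: Me3SnOH (3 equiv), ClCH2CH2Cl, 70 °C; then 0.1 M aq. HCl, 0 °C
Reagents that add atoms: trimethyltin hydroxide (C[Sn](C)(C)O)
Why: Trimethyltin hydroxide cleaves methyl esters under near-neutral conditions and should select the glycidic ester, activated by its α-oxygen and α-keto group, over the C4 ester on a tetrasubstituted alkene flanked by the ketal and the heptenyl-bearing carbon, while free hydroxide, which could open the non-enolisable β-keto ester by retro-Claisen attack, is avoided (chemoselective ester hydrolysis).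

Step 7
Reactants: 10 tiglic acid [(E)-2-methylbut-2-enoic acid]
Product: 12 2-methyl-1,1-bis(trimethylsilyloxy)buta-1,3-diene, via dilithium dienediolate 11 (not isolated)
Conditions: LDA (2.2 equiv), THF, −78 → 0 °C; Me3SiCl (2.5 equiv), −78 °C → rt; distillation
Reagents that add atoms: chlorotrimethylsilane (C[Si](C)(C)Cl)
Why: Double deprotonation of tiglic acid at the carboxyl group and the γ-methyl group gives the extended dienediolate, which Me3SiCl silylates on both oxygens to the vinylogous bis(silyl) ketene acetal (dienolate formation and O-silyl trapping).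

Step 8
Reactants: 9 (1R,6S)-3-[(E)-hept-1-en-1-yl]-5,5-dimethoxy-4-(methoxycarbonyl)-2-oxo-7-oxabicyclo[4.1.0]hept-3-ene-1-carboxylic acid and 12 2-methyl-1,1-bis(trimethylsilyloxy)buta-1,3-diene
Product: 15 (E)-4-[(1R,6S)-3-[(E)-hept-1-en-1-yl]-5,5-dimethoxy-4-(methoxycarbonyl)-2-oxo-7-oxabicyclo[4.1.0]hept-3-en-1-yl]-2-methylbut-2-enoic acid, via Barton ester 13 (not isolated), via trimethylsilyl ester 14 (not isolated)
Conditions: N-hydroxypyridine-2-thione, DIC, DMAP (cat.), PhCF3, 0 °C, dark; then 12 (6 equiv), 450 nm LED, 5 °C; aq. citric acid work-up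
Reagents that add atoms: none
Why: Proposed new method: visible-light homolysis of the Barton ester and loss of CO2 give the oxiranyl σ-radical at C1, which adds to the unsubstituted terminus (C4') of the s-trans dienediolate; the resulting 1,1-bis(silyloxy)allyl radical carries the chain by taking the 2-pyridylthio group from a second Barton ester, and Me3Si–SPy is then expelled through the bis(silyloxy)allyl cation to leave the silyl ester of the conjugated acid. The closest known reaction types are the Barton decarboxylative radical addition to alkenes and the alkylation of silyl enol ethers and ketene acetals by decarboxylatively generated radicals, whereas vinylogous capture by an oxiranyl radical at a fully substituted ring-fusion carbon is without precedent. No ring is closed. No new stereocentre is formed: C1 keeps its configuration because the oxirane must stay cis-fused to the six-membered ring, so the radical cannot invert and the new bond can form only on the face that the carboxyl group left, and the E geometry of C2'=C3' follows from attack on the s-trans diene (the s-cis form suffers a clash between C4'H2 and the Z-OSiMe3 group) and from A(1,3) strain in the allyl cation. The step needs terminal (γ) attack, secured by the unhindered CH2 and the delocalised adduct radical, and intermolecular capture faster than thiopyridyl transfer to C1 or 1,5-hydrogen transfer from a ketal methoxy group, secured by the high rate of σ-radical addition to a 1,3-diene used in sixfold excess in a solvent without weak C–H bonds; an anionic or thermal decarboxylation, which would open the oxirane of a glycidic acid, is avoided because the carboxyl group leaves as a radical.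

Step 9
Reactants: 15 (E)-4-[(1R,6S)-3-[(E)-hept-1-en-1-yl]-5,5-dimethoxy-4-(methoxycarbonyl)-2-oxo-7-oxabicyclo[4.1.0]hept-3-en-1-yl]-2-methylbut-2-enoic acid
Product: 16 (E)-4-[(1S,2R,6S)-3-[(E)-hept-1-en-1-yl]-2-hydroxy-4-(hydroxymethyl)-5,5-dimethoxy-7-oxabicyclo[4.1.0]hept-3-en-1-yl]-2-methylbut-2-enoic acid
Conditions: DIBAL-H (6 equiv), THF, −78 → −30 °C; Rochelle salt work-up
Reagents that add atoms: none
Why: DIBAL-H coordinated to the oxirane oxygen delivers hydride to the C2 ketone from the epoxide face, anti to the C1 side chain, giving the anti-epoxy alcohol (2R), and the excess reagent reduces the conjugated C4 methyl ester to the allylic alcohol while the side-chain acid is masked as its aluminium carboxylate (epoxide-directed, chemoselective hydride reduction).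

Step 10
Reactants: 16 (E)-4-[(1S,2R,6S)-3-[(E)-hept-1-en-1-yl]-2-hydroxy-4-(hydroxymethyl)-5,5-dimethoxy-7-oxabicyclo[4.1.0]hept-3-en-1-yl]-2-methylbut-2-enoic acid
Product: 17 (E)-4-[(1S,2R,6S)-3-[(E)-hept-1-en-1-yl]-2-hydroxy-4-(hydroxymethyl)-5-oxo-7-oxabicyclo[4.1.0]hept-3-en-1-yl]-2-methylbut-2-enoic acid
Conditions: 48% aq. HF, MeCN, 0 °C
Reagents that add atoms: water (O)
Why: Acid-catalysed hydrolysis of the dimethyl ketal through its oxocarbenium ion unmasks the C5 enone carbonyl under conditions mild enough to spare the oxirane and the allylic C2 alcohol.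

Step 11
Reactants: 17 (E)-4-[(1S,2R,6S)-3-[(E)-hept-1-en-1-yl]-2-hydroxy-4-(hydroxymethyl)-5-oxo-7-oxabicyclo[4.1.0]hept-3-en-1-yl]-2-methylbut-2-enoic acid
Product: 18 (E)-4-[(1S,2R,5R,6R)-3-[(E)-hept-1-en-1-yl]-2,5-dihydroxy-4-(hydroxymethyl)-7-oxabicyclo[4.1.0]hept-3-en-1-yl]-2-methylbut-2-enoic acid
Conditions: NaBH4, CeCl3·7H2O, MeOH, −78 °C; pH 4 buffer
Reagents that add atoms: none
Why: Luche 1,2-reduction adds hydride to the C5 enone carbonyl anti to the adjacent C6–O bond of the oxirane (Felkin–Anh, polar substituent antiperiplanar), giving the syn-epoxy alcohol (5R) without conjugate reduction.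

**Compound list**

1 | dimethyl 2,5-dihydroxyterephthalate | COC(=O)c1cc(O)c(C(=O)OC)cc1O | starting material
2 | dimethyl 2-hydroxy-5-methoxyterephthalate | COC(=O)c1cc(OC)c(C(=O)OC)cc1O | intermediate
3 | dimethyl 3-bromo-2-hydroxy-5-methoxyterephthalate | COC(=O)c1cc(OC)c(C(=O)OC)c(Br)c1O | intermediate
4 | (E)-hept-1-en-1-ylboronic acid | CCCCC/C=C/B(O)O | starting material
5 | dimethyl 3-[(E)-hept-1-en-1-yl]-2-hydroxy-5-methoxyterephthalate | CCCCC/C=C/c1c(O)c(C(=O)OC)cc(OC)c1C(=O)OC | intermediate
6 | dimethyl 2-[(E)-hept-1-en-1-yl]-6,6-dimethoxy-3-oxocyclohexa-1,4-diene-1,4-dicarboxylate | CCCCC/C=C/C1=C(C(=O)OC)C(OC)(OC)C=C(C(=O)OC)C1=O | intermediate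
7 | dimethyl (1R,6S)-3-[(E)-hept-1-en-1-yl]-5,5-dimethoxy-2-oxo-7-oxabicyclo[4.1.0]hept-3-ene-1,4-dicarboxylate | CCCCC/C=C/C1=C(C(=O)OC)C(OC)(OC)[C@H]2O[C@@]2(C(=O)OC)C1=O | intermediate
8 | 4-methyl 1-trimethylstannyl (1R,6S)-3-[(E)-hept-1-en-1-yl]-5,5-dimethoxy-2-oxo-7-oxabicyclo[4.1.0]hept-3-ene-1,4-dicarboxylate | CCCCC/C=C/C1=C(C(=O)OC)C(OC)(OC)[C@H]2O[C@@]2(C(=O)O[Sn](C)(C)C)C1=O | intermediate
9 | (1R,6S)-3-[(E)-hept-1-en-1-yl]-5,5-dimethoxy-4-(methoxycarbonyl)-2-oxo-7-oxabicyclo[4.1.0]hept-3-ene-1-carboxylic acid | CCCCC/C=C/C1=C(C(=O)OC)C(OC)(OC)[C@H]2O[C@@]2(C(=O)O)C1=O | intermediate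
10 | tiglic acid [(E)-2-methylbut-2-enoic acid] | C/C=C(\C)C(=O)O | starting material
11 | dilithium 2-methylbuta-1,3-diene-1,1-diolate | [Li+].[Li+].[O-]C([O-])=C(C)C=C | intermediate
12 | 2-methyl-1,1-bis(trimethylsilyloxy)buta-1,3-diene | C=CC(C)=C(O[Si](C)(C)C)O[Si](C)(C)C | intermediate
13 | 4-methyl 1-[2-thioxopyridin-1(2H)-yl] (1R,6S)-3-[(E)-hept-1-en-1-yl]-5,5-dimethoxy-2-oxo-7-oxabicyclo[4.1.0]hept-3-ene-1,4-dicarboxylate (Barton ester of 9) | CCCCC/C=C/C1=C(C(=O)OC)C(OC)(OC)[C@H]2O[C@@]2(C(=O)ON3C=CC=CC3=S)C1=O | intermediate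
14 | trimethylsilyl (E)-4-[(1R,6S)-3-[(E)-hept-1-en-1-yl]-5,5-dimethoxy-4-(methoxycarbonyl)-2-oxo-7-oxabicyclo[4.1.0]hept-3-en-1-yl]-2-methylbut-2-enoate | CCCCC/C=C/C1=C(C(=O)OC)C(OC)(OC)[C@H]2O[C@@]2(C/C=C(\C)C(=O)O[Si](C)(C)C)C1=O | intermediate
15 | (E)-4-[(1R,6S)-3-[(E)-hept-1-en-1-yl]-5,5-dimethoxy-4-(methoxycarbonyl)-2-oxo-7-oxabicyclo[4.1.0]hept-3-en-1-yl]-2-methylbut-2-enoic acid | CCCCC/C=C/C1=C(C(=O)OC)C(OC)(OC)[C@H]2O[C@@]2(C/C=C(\C)C(=O)O)C1=O | intermediate
16 | (E)-4-[(1S,2R,6S)-3-[(E)-hept-1-en-1-yl]-2-hydroxy-4-(hydroxymethyl)-5,5-dimethoxy-7-oxabicyclo[4.1.0]hept-3-en-1-yl]-2-methylbut-2-enoic acid | CCCCC/C=C/C1=C(CO)C(OC)(OC)[C@H]2O[C@@]2(C/C=C(\C)C(=O)O)[C@@H]1O | intermediate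
17 | (E)-4-[(1S,2R,6S)-3-[(E)-hept-1-en-1-yl]-2-hydroxy-4-(hydroxymethyl)-5-oxo-7-oxabicyclo[4.1.0]hept-3-en-1-yl]-2-methylbut-2-enoic acid | CCCCC/C=C/C1=C(CO)C(=O)[C@H]2O[C@@]2(C/C=C(\C)C(=O)O)[C@@H]1O | intermediate
18 | (E)-4-[(1S,2R,5R,6R)-3-[(E)-hept-1-en-1-yl]-2,5-dihydroxy-4-(hydroxymethyl)-7-oxabicyclo[4.1.0]hept-3-en-1-yl]-2-methylbut-2-enoic acid | CCCCC/C=C/C1=C(CO)[C@@H](O)[C@H]2O[C@@]2(C/C=C(\C)C(=O)O)[C@@H]1O | target

**Step count and risks**

Total step count: 11. Longest linear sequence: 10 (steps 1–6 and 8–11).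

Steps most likely to fail:

Step 8 (proposed new method). The oxiranyl radical may be quenched by 1,5-hydrogen transfer from a ketal methoxy group or by thiopyridyl capture before it meets the diene, and the electron-rich adduct radical may fail to carry the chain or may collapse with loss of alkene geometry. The fallback uses known chemistry, avoids any radical at C1 and attaches the side chain before dearomatisation. It sets out from 5: the less hindered, phenol-flanked ester is saponified (NaOH, aq. MeOH; the other ester is di-ortho-substituted) to the salicylic acid F1. Silver-catalysed protodecarboxylation (Ag2CO3, AcOH, DMSO, 120 °C) gives the phenol F2. Its sodium phenoxide is C-alkylated at the only free ortho position with methyl (E)-4-bromo-2-methylbut-2-enoate in toluene to the C-allylated phenol F3. PhI(OAc)2 in MeOH gives the dienone F4, and the tartrate-controlled epoxidation of step 5 gives the epoxy ketone F5. Me3SnOH then cleaves the unhindered side-chain methyl ester, and the route is rejoined at 15.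

Step 5. Peroxide addition may lose site selectivity (attack at C3 or at the heptenyl terminus) or facial selectivity, because an ester on the enone may weaken tartrate control. The fallback gives up asymmetric induction for resolution. It sets out from 6: racemic Weitz–Scheffer epoxidation (t-BuOOH, DBU, CH2Cl2) gives 7 together with its enantiomer F6, which is removed by preparative chiral SFC, and the route is rejoined at 7.

Step 6. Hydrolysis may lose chemoselectivity, either by attack on the C2 ketone followed by retro-Claisen ring cleavage or by cleavage of the C4 ester. The fallback installs an orthogonal ester at the arene stage. It sets out from 5: Ti(OiPr)4-catalysed transesterification of the phenol-assisted ester with allyl alcohol gives the allyl methyl diester F7. PhI(OAc)2 in MeOH gives the allyl ester dienone F8, and tartrate-controlled epoxidation gives the allyl glycidate F9. Pd(PPh3)4 with morpholine removes the allyl group under neutral conditions, and the route is rejoined at 9.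

Further compounds
F1 | step 8 | 3-[(E)-hept-1-en-1-yl]-2-hydroxy-5-methoxy-4-(methoxycarbonyl)benzoic acid | CCCCC/C=C/c1c(O)c(C(=O)O)cc(OC)c1C(=O)OC
F2 | step 8 | methyl 2-[(E)-hept-1-en-1-yl]-3-hydroxy-6-methoxybenzoate | CCCCC/C=C/c1c(O)ccc(OC)c1C(=O)OC
F3 | step 8 | methyl 2-[(E)-hept-1-en-1-yl]-3-hydroxy-6-methoxy-4-[(E)-4-methoxy-3-methyl-4-oxobut-2-en-1-yl]benzoate | CCCCC/C=C/c1c(O)c(C/C=C(\C)C(=O)OC)cc(OC)c1C(=O)OC
F4 | step 8 | methyl 2-[(E)-hept-1-en-1-yl]-6,6-dimethoxy-4-[(E)-4-methoxy-3-methyl-4-oxobut-2-en-1-yl]-3-oxocyclohexa-1,4-diene-1-carboxylate | CCCCC/C=C/C1=C(C(=O)OC)C(OC)(OC)C=C(C/C=C(\C)C(=O)OC)C1=O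
F5 | step 8 | methyl (1R,6S)-3-[(E)-hept-1-en-1-yl]-5,5-dimethoxy-1-[(E)-4-methoxy-3-methyl-4-oxobut-2-en-1-yl]-2-oxo-7-oxabicyclo[4.1.0]hept-3-ene-4-carboxylate | CCCCC/C=C/C1=C(C(=O)OC)C(OC)(OC)[C@H]2O[C@@]2(C/C=C(\C)C(=O)OC)C1=O
F6 | step 5 | dimethyl (1S,6R)-3-[(E)-hept-1-en-1-yl]-5,5-dimethoxy-2-oxo-7-oxabicyclo[4.1.0]hept-3-ene-1,4-dicarboxylate | CCCCC/C=C/C1=C(C(=O)OC)C(OC)(OC)[C@@H]2O[C@]2(C(=O)OC)C1=O
F7 | step 6 | 1-allyl 4-methyl 3-[(E)-hept-1-en-1-yl]-2-hydroxy-5-methoxyterephthalate | CCCCC/C=C/c1c(O)c(C(=O)OCC=C)cc(OC)c1C(=O)OC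
F8 | step 6 | 4-allyl 1-methyl 2-[(E)-hept-1-en-1-yl]-6,6-dimethoxy-3-oxocyclohexa-1,4-diene-1,4-dicarboxylate | CCCCC/C=C/C1=C(C(=O)OC)C(OC)(OC)C=C(C(=O)OCC=C)C1=O
F9 | step 6 | 1-allyl 4-methyl (1R,6S)-3-[(E)-hept-1-en-1-yl]-5,5-dimethoxy-2-oxo-7-oxabicyclo[4.1.0]hept-3-ene-1,4-dicarboxylate | CCCCC/C=C/C1=C(C(=O)OC)C(OC)(OC)[C@H]2O[C@@]2(C(=O)OCC=C)C1=O
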